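Numbering (ent-kaurane): ring A = C1–C5 + C10; C18 = CH3 and C19 = CH2OH on C4; C6 = CH2OAc on C5; C20 = OCH2 on C10; C7 = lactone C=O; C8, C9, C11–C16 = bicyclo[3.2.1]octane; C17 = exocyclic CH2.
Cuts, in retrosynthetic order: C16=C17 (methylenation), C13–C16 (ring D), C9–C11 and C8–C14 (ring C), C8=C9 and O–C7 (spiro δ-lactone), and last C5–C10 together with C3–C4 (ring A).
Enabling feature: three neighbouring ring A carbons (quaternary C4, tertiary C5, spiro-quaternary C10) hold their oxygenated one-carbon arms C19, C6 and C20 on one face, and C10 adjoins the oxygen-bearing C1. An endo [4+2] union of a 3-methylbutenolide (C4=C5, with C19 and C6 in its ring) with a diene C3=C2–C1(O)=C10 leaves exactly this pattern, and the 1,3-related O1 and O20 can be clasped by one silicon atom, which freezes the geometry at C10.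
Forward order of rings: temporary dioxasiline, ring A (Diels–Alder), spiro lactone (acetoacetylation, Knoevenagel), ring C (butadiene Diels–Alder), ring D (palladium-mediated cycloalkenylation); methylenation and desilylation finish.
Stereochemistry: (+)-menthol fixes the 5S acetal carbon of the butenolide, which steers the diene to one face (C4, C5). Endo alignment plus the locked diene sets C10, axial hydride attack sets C1, diene approach on the C1 flank of the lactone sets C8 and C9, and the bridge dictates C13.

Key step: step 9

Assumption: the hemiacetal of step 1 and the intermediates of the diene arm (steps 3 to 7) are carried as racemates or diastereomer mixtures, because their stereocentres are equilibrated in step 2 or erased in step 8.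
Abbreviations: PMB = 4-methoxybenzyl, TBDPS = tert-butyldiphenylsilyl, Men = (1S,2R,5S)-menthyl, DMAP = 4-dimethylaminopyridine.

Step 1
Reactants: 1 3-methyl-2-furoic acid
Product: 2 5-hydroxy-3-methyl-2(5H)-furanone (racemic hemiacetal)
Conditions: O2, 5,10,15,20-tetraphenylporphyrin (cat.), visible light, CH2Cl2, 0 °C
Reagents that add atoms: dioxygen O=O
Why: Furan photooxygenation: singlet oxygen adds [4+2] across C2/C5 and the endoperoxide fragments with loss of CO2, so the former carboxyl-bearing carbon becomes the lactone carbonyl next to the methyl group, while the new hemiacetal carbon forms racemic and is settled in step 2.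

Step 2
Reactants: 2 5-hydroxy-3-methyl-2(5H)-furanone; 3 (+)-menthol, (1S,2R,5S)-2-isopropyl-5-methylcyclohexanol
Product: 4 (5S)-5-[(1S,2R,5S)-menthyloxy]-3-methyl-2(5H)-furanone
Conditions: camphor-10-sulfonic acid (cat.), toluene, reflux, Dean–Stark trap; crystallisation from hexane, mother liquor re-equilibrated with the same acid
Reagents that add atoms: none
Why: Acid-catalysed acetalisation of the pseudo-acid gives two acetal epimers that interconvert under acid, so crystallisation with recycling should funnel the material into the 5S epimer, the pairing that mirrors the crystalline epimer of the parent menthyloxyfuranone series.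

Step 3
Reactants: 5 2-(hydroxymethyl)propane-1,3-diol
Product: 6 [2-(4-methoxyphenyl)-1,3-dioxan-5-yl]methanol (cis/trans mixture)
Conditions: 4-methoxybenzaldehyde dimethyl acetal, camphor-10-sulfonic acid (cat.), THF, rt
Reagents that add atoms: 4-methoxybenzaldehyde dimethyl acetal COc1ccc(cc1)C(OC)OC
Why: Transacetalisation closes a six-membered 1,3-dioxane over two of the three equivalent arms and leaves the third hydroxymethyl group free.

Step 4
Reactants: 6 [2-(4-methoxyphenyl)-1,3-dioxan-5-yl]methanol
Product: 7 2-(4-methoxyphenyl)-1,3-dioxane-5-carbaldehyde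
Conditions: SO3·pyridine, DMSO, Et3N, CH2Cl2, 0 °C
Reagents that add atoms: none
Why: The Parikh–Doering oxidation stops at the aldehyde and is mild and cold enough to avoid β-elimination of the acetal oxygens.

Step 5
Reactants: 7 2-(4-methoxyphenyl)-1,3-dioxane-5-carbaldehyde; 8 vinylmagnesium bromide
Product: 9 1-[2-(4-methoxyphenyl)-1,3-dioxan-5-yl]prop-2-en-1-ol (stereoisomer mixture)
Conditions: THF, −78 → 0 °C; aq. NH4Cl
Reagents that add atoms: none
Why: Grignard 1,2-addition brings in C2 and C3, and the uncontrolled carbinol centre is destroyed again in step 7.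

Step 6
Reactants: 9 1-[2-(4-methoxyphenyl)-1,3-dioxan-5-yl]prop-2-en-1-ol
Product: 10 2-[(4-methoxybenzyloxy)methyl]pent-4-ene-1,3-diol (diastereomer mixture)
Conditions: iBu2AlH (3.5 equiv), CH2Cl2, −78 → 0 °C; aq. potassium sodium tartrate
Reagents that add atoms: none
Why: Reductive opening of the 4-methoxybenzylidene acetal (aluminium coordination, hydride delivery to the oxocarbenium ion) gives one PMB ether and one primary alcohol, and opening at either oxygen is productive because the resulting diastereomers converge in step 8.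

Step 7
Reactants: 10 2-[(4-methoxybenzyloxy)methyl]pent-4-ene-1,3-diol
Product: 11 4-(hydroxymethyl)-5-(4-methoxybenzyloxy)pent-1-en-3-one (racemic, used at once)
Conditions: activated MnO2 (excess), CH2Cl2, rt; filtration, cold concentration
Reagents that add atoms: none
Why: Chemoselective allylic oxidation with MnO2 touches only the vinyl carbinol and works under neutral conditions, which spare the labile β-hydroxy vinyl ketone.

Step 8
Reactants: 11 4-(hydroxymethyl)-5-(4-methoxybenzyloxy)pent-1-en-3-one
Product: 12 2,2-di-tert-butyl-5-[(4-methoxybenzyloxy)methyl]-6-vinyl-4H-1,3,2-dioxasiline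
Conditions: tBu2Si(OTf)2, Et3N, CH2Cl2, −78 → 0 °C
Reagents that add atoms: di-tert-butylsilyl bis(trifluoromethanesulfonate) CC(C)(C)[Si](OS(=O)(=O)C(F)(F)F)(OS(=O)(=O)C(F)(F)F)C(C)(C)C
Why: Silyl triflate/amine enol silylation: after O-silylation of the primary alcohol the second Si–OTf silylates the ketone oxygen intramolecularly while Et3N removes the only α-hydrogen, and the six-membered ring forces O1 and C20 cis on C1=C10, so C20 is the outside and C9 the inside substituent of the s-cis diene.

Step 9
Reactants: 4 (5S)-5-[(1S,2R,5S)-menthyloxy]-3-methyl-2(5H)-furanone; 12 2,2-di-tert-butyl-5-[(4-methoxybenzyloxy)methyl]-6-vinyl-4H-1,3,2-dioxasiline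
Product: 13 ring A cycloadduct: a cyclohexene whose C1=C2 silyl enol ether is still tied to O20 through the di-tert-butylsilylene ring and which is cis-fused at C4/C5 to the menthyloxy γ-lactone (C19, C6 and C20 on one face; C18, H5 and the C9H2OPMB arm on the other; OMen trans to C10 on the lactone)
Conditions: 12 (1.5 equiv), 2,6-di-tert-butyl-4-methylphenol (cat.), CH2Cl2, 1.3 GPa, 40 °C
Reagents that add atoms: none
Why: Proposed new method: the reaction is a concerted, asynchronous normal-demand [4+2] cycloaddition in which the donor terminus C10 of the silyl dienol ether bonds ahead to the butenolide β-carbon C5 and C3 follows onto the methyl-bearing α-carbon C4, and pressure is chosen because it accelerates this bond-forming path far more than the competing 1,5-hydrogen shift of the diene. The closest known reaction types are the thermal endo, anti-facial additions of 5-alkoxy-2(5H)-furanones to 2-silyloxybutadienes and the cycloadditions of 2-substituted 1-vinylcyclohexenes that create angular quaternary carbons, whereas an α-methylbutenolide has not been combined with a silylene-locked, fully substituted diene terminus. Ring A (C1 to C5 and C10) is closed intermolecularly and suprafacially on both partners by the bonds C5–C10 and C3–C4. C5 and C4 are controlled by the 5S acetal carbon (the future C6), whose menthyloxy group blocks one butenolide face, together with the cis geometry of the ring alkene, and C10 is controlled by endo alignment of the lactone under the diene combined with the ring-fixed diene geometry, which puts the outside arm C20 cis and the inside arm C9 trans to C6 and C19. The step needs head-to-head regiochemistry, endo orientation and anti facial attack, secured respectively by the polar match of C10 with C5 (which also pairs the crowded terminus with the CH carbon and the free terminus with the carbon that becomes quaternary C4), by secondary overlap of the C19 carbonyl with C1 and C2, and by the acetal substituent.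

Step 10
Reactants: 13 ring A cycloadduct
Product: 14 C6,C19-diol of ring A (silylene enol ether and C9 PMB ether intact; C4, C5, C10 as in 13)
Conditions: LiAlH4, THF, 0 °C → rt; aqueous work-up
Reagents that add atoms: none
Why: LiAlH4 reduction of the γ-alkoxy lactone takes C19 to the carbinol, the released hemiacetal collapses to the C6 aldehyde that is reduced in turn with liberation of menthol, and neither the silyl enol ether, the PMB ether nor any stereocentre is touched.

Step 11
Reactants: 14 C6,C19-diol of ring A
Product: 15 C19 TBDPS ether with free C6 hydroxyl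
Conditions: TBDPSCl (1.05 equiv), imidazole, DMF, 0 °C → rt
Reagents that add atoms: tert-butylchlorodiphenylsilane CC(C)(C)[Si](Cl)(c1ccccc1)c1ccccc1
Why: Sterically governed monosilylation of a diol: the bulky chlorosilane should take the C19 hydroxyl, whose oxygen can turn outward over C3, in preference to the C6 hydroxyl, which is wedged between the quaternary C4 and C10 and meets a syn-pentane contact in every rotamer.

Step 12
Reactants: 15 C19 TBDPS ether with free C6 hydroxyl
Product: 16 C6 acetate, C19 TBDPS ether (silylene enol ether and PMB ether intact)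
Conditions: Ac2O, pyridine, DMAP (cat.), CH2Cl2, rt
Reagents that add atoms: acetic anhydride CC(=O)OC(C)=O
Why: DMAP-catalysed acetylation of the only remaining hydroxyl installs the first acetate of the target.

Step 13
Reactants: 16 C6 acetate, C19 TBDPS ether
Product: 17 C1 ketone with free C20 hydroxyl (C6 OAc, C19 OTBDPS, C9 OPMB)
Conditions: HF·pyridine, excess pyridine, THF, 0 °C
Reagents that add atoms: none
Why: Buffered fluoride cleaves the silylene, one of whose Si–O bonds is an enol ether, much faster than the TBDPS ether, the enol tautomerises to the C1 ketone, and the quaternary C10 rules out β-elimination of the new β-hydroxy ketone.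

Step 14
Reactants: 17 C1 ketone with free C20 hydroxyl
Product: 18 C1,C20-diol of ring A with equatorial C1 hydroxyl cis to C20, C6 and C19 (C6 OAc, C19 OTBDPS, C9 OPMB)
Conditions: NaBH4, CeCl3·7H2O, MeOH, −40 °C
Reagents that add atoms: none
Why: Luche reduction: the small external hydride attacks the C1 carbonyl axially from the face opposite the axial C20 and C19 arms, giving the equatorial alcohol on the same face as C20, while the cold, weakly basic medium suppresses retro-aldol loss of C20.

Step 15
Reactants: 18 C1,C20-diol of ring A; 19 2,2,6-trimethyl-4H-1,3-dioxin-4-one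
Product: 21 C20 acetoacetate of diol 18 (C1 hydroxyl free), via acetylketene 20 (not isolated)
Conditions: 19 (1.05 equiv), toluene, 110 °C
Reagents that add atoms: none
Why: Acylketene acetoacetylation: thermal cycloreversion of 19 releases acetone and acetylketene, which should acylate the primary C20 hydroxyl faster than the secondary C1 hydroxyl next to quaternary C10, and any C1 ester can drain to the primary ester by 1,3-acyl shift at this temperature.

Step 16
Reactants: 21 C20 acetoacetate
Product: 22 C1 acetate of the C20 acetoacetate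
Conditions: Ac2O, pyridine, DMAP (cat.), CH2Cl2, 0 °C → rt
Reagents that add atoms: acetic anhydride CC(=O)OC(C)=O
Why: DMAP-catalysed acetylation of the hindered secondary alcohol installs the second acetate with retention at C1.

Step 17
Reactants: 22 C1 acetate of the C20 acetoacetate
Product: 23 C9 primary alcohol (PMB removed)
Conditions: DDQ, CH2Cl2/pH 7 phosphate buffer, 0 °C
Reagents that add atoms: none
Why: Oxidative cleavage of the electron-rich benzyl ether by DDQ runs under neutral buffered conditions, which keep the neighbouring esters from migrating to the freed C9 hydroxyl and so protect the identity of the two arms on C10.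

Step 18
Reactants: 23 C9 primary alcohol
Product: 24 C9 aldehyde on quaternary C10
Conditions: Dess–Martin periodinane, CH2Cl2, 0 °C → rt
Reagents that add atoms: none
Why: The Dess–Martin oxidation copes with neopentyl alcohols under near-neutral conditions, and the aldehyde has no α-hydrogen and can neither epimerise nor eliminate.

Step 19
Reactants: 24 C9 aldehyde
Product: 25 spiro 3-acetyl-5,6-dihydro-2H-pyran-2-one (C8=C9 bearing the C15 acetyl and the C7 lactone carbonyl; C10 spiro to ring A)
Conditions: piperidine (cat.), AcOH (cat.), 4 Å molecular sieves, CH2Cl2, rt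
Reagents that add atoms: none
Why: Intramolecular Knoevenagel condensation of the acetoacetate methylene (C8) with the C9 aldehyde closes the six-membered unsaturated lactone and leaves C10 untouched.

Step 20
Reactants: 25 spiro 3-acetyl-5,6-dihydro-2H-pyran-2-one; 26 buta-1,3-diene
Product: 27 ring C adduct: cyclohexene (C12=C13) cis-fused to the lactone, acetyl on quaternary C8 cis to H9, C11 and C14 on the C1 flank of the lactone
Conditions: ZnCl2 (1.5 equiv), 26 (excess), CH2Cl2/Et2O, sealed tube, 0 °C → rt
Reagents that add atoms: none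
Why: Lewis acid-promoted Diels–Alder reaction of a chelating, doubly activated dienophile, a class known to react despite a neighbouring quaternary carbon; suprafacial addition makes C11 and C14 cis, and the diene should come to the lactone face flanked only by the C1 oxygen rather than the face screened by the C5 branch (C6H2OAc and the axial C19H2OTBDPS), which sets C9 and C8.

Step 21
Reactants: 27 ring C adduct
Product: 28 C15 trimethylsilyl enol ether (C15=C16H2) of 27
Conditions: TMSOTf (1.3 equiv), Et3N, CH2Cl2, 0 °C
Reagents that add atoms: trimethylsilyl trifluoromethanesulfonate C[Si](C)(C)OS(=O)(=O)C(F)(F)F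
Why: Soft enolisation silylates the methyl ketone, whose only α-hydrogens are on C16 because C8 is quaternary, well before the less reactive esters.

Step 22
Reactants: 28 C15 trimethylsilyl enol ether
Product: 29 bicyclo[3.2.1]octenone with C15 ketone, new C13–C16 bond and C11=C12 alkene
Conditions: Pd(OAc)2 (1.1 equiv), MeCN, rt
Reagents that add atoms: none
Why: Oxidative cycloalkenylation of a silyl enol ether by divalent palladium, an intramolecular relative of the Saegusa–Ito reaction: the palladium enolate adds in the 5-exo mode across C13=C12 on the only face the C8 acetyl can reach, which fixes C13, and β-hydride elimination can go only toward C11, with release of zerovalent palladium.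

Step 23
Reactants: 29 bicyclo[3.2.1]octenone
Product: 30 saturated bicyclo[3.2.1]octan-15-one
Conditions: H2 (1 atm), 10% Pd on carbon, EtOAc, rt
Reagents that add atoms: none
Why: Catalytic hydrogenation saturates the disubstituted C11=C12 alkene, the only reducible group left, and creates no stereocentre.

Step 24
Reactants: 30 saturated bicyclo[3.2.1]octan-15-one
Product: 32 C16 dimethylaminomethyl ketone (Mannich base; C16 epimers), via C15 trimethylsilyl enol ether 31 (not isolated)
Conditions: TMSOTf, Et3N, CH2Cl2, 0 °C → rt; volatiles removed; Me2N=CH2 I (Eschenmoser's salt), CH2Cl2, rt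
Reagents that add atoms: trimethylsilyl trifluoromethanesulfonate C[Si](C)(C)OS(=O)(=O)C(F)(F)F (its silyl group stays only in 31); N,N-dimethylmethyleneiminium iodide C[N+](C)=C.[I-]
Why: Mannich reaction of a silyl enol ether with a preformed iminium salt: enolisation can go only toward C16 because C8 is quaternary, base-free conditions spare the acetates, and the C16 configuration is irrelevant.

Step 25
Reactants: 32 C16 dimethylaminomethyl ketone
Product: 34 O19-TBDPS ether of isodojaponin D, via quaternary methiodide 33 (not isolated)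
Conditions: MeI, CH2Cl2/Et2O, rt; then sat. aq. NaHCO3, CH2Cl2, rt
Reagents that add atoms: iodomethane CI (its methyl group stays only in 33)
Why: Quaternisation followed by Hofmann-type E1cB elimination of trimethylamine under weak base delivers the exocyclic C16=C17 enone.

Step 26
Reactants: 34 O19-TBDPS ether of isodojaponin D
Product: 35 isodojaponin D
Conditions: HF·pyridine, pyridine, THF, 0 °C → rt (plastic vessel)
Reagents that add atoms: none
Why: Fluoride desilylation in a weakly acidic, non-nucleophilic medium frees the C19 hydroxyl and should spare the enone, the lactone and both acetates and avoid base-induced acetyl migration.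

Compound list
1 | 3-methyl-2-furoic acid | Cc1ccoc1C(=O)O | starting material
2 | 5-hydroxy-3-methyl-2(5H)-furanone (racemic) | CC1=CC(O)OC1=O | intermediate
3 | (+)-menthol, (1S,2R,5S) | CC(C)[C@H]1CC[C@H](C)C[C@@H]1O | starting material
4 | (5S)-5-[(1S,2R,5S)-menthyloxy]-3-methyl-2(5H)-furanone | CC1=C[C@@H](O[C@H]2C[C@@H](C)CC[C@@H]2C(C)C)OC1=O | intermediate
5 | 2-(hydroxymethyl)propane-1,3-diol | OCC(CO)CO | starting material
6 | [2-(4-methoxyphenyl)-1,3-dioxan-5-yl]methanol | OCC1COC(c2ccc(OC)cc2)OC1 | intermediate
7 | 2-(4-methoxyphenyl)-1,3-dioxane-5-carbaldehyde | O=CC1COC(c2ccc(OC)cc2)OC1 | intermediate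
8 | vinylmagnesium bromide | C=C[Mg]Br | starting material
9 | 1-[2-(4-methoxyphenyl)-1,3-dioxan-5-yl]prop-2-en-1-ol | C=CC(O)C1COC(c2ccc(OC)cc2)OC1 | intermediate
10 | 2-[(4-methoxybenzyloxy)methyl]pent-4-ene-1,3-diol | C=CC(O)C(CO)COCc1ccc(OC)cc1 | intermediate
11 | 4-(hydroxymethyl)-5-(4-methoxybenzyloxy)pent-1-en-3-one | C=CC(=O)C(CO)COCc1ccc(OC)cc1 | intermediate
12 | 2,2-di-tert-butyl-5-[(4-methoxybenzyloxy)methyl]-6-vinyl-4H-1,3,2-dioxasiline | C=CC1=C(COCc2ccc(OC)cc2)CO[Si](C(C)(C)C)(C(C)(C)C)O1 | intermediate
13 | ring A cycloadduct (silylene enol ether, cis-fused menthyloxy lactone) | COc1ccc(cc1)COC[C@]2(CO[Si](C(C)(C)C)(C(C)(C)C)O3)C3=CC[C@@](C)(C(=O)O4)[C@H]2[C@H]4O[C@H]5C[C@@H](C)CC[C@@H]5C(C)C | intermediate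
14 | C6,C19-diol of ring A | COc1ccc(cc1)COC[C@]2(CO[Si](C(C)(C)C)(C(C)(C)C)O3)C3=CC[C@@](C)(CO)[C@H]2CO | intermediate
15 | C19 TBDPS ether, C6 alcohol | COc1ccc(cc1)COC[C@]2(CO[Si](C(C)(C)C)(C(C)(C)C)O3)C3=CC[C@@](C)(CO[Si](c4ccccc4)(c5ccccc5)C(C)(C)C)[C@H]2CO | intermediate
16 | C6 acetate, C19 TBDPS ether | COc1ccc(cc1)COC[C@]2(CO[Si](C(C)(C)C)(C(C)(C)C)O3)C3=CC[C@@](C)(CO[Si](c4ccccc4)(c5ccccc5)C(C)(C)C)[C@H]2COC(C)=O | intermediate
17 | C1 ketone with free C20 hydroxyl | COc1ccc(cc1)COC[C@]2(CO)C(=O)CC[C@@](C)(CO[Si](c3ccccc3)(c4ccccc4)C(C)(C)C)[C@H]2COC(C)=O | intermediate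
18 | C1,C20-diol of ring A (C6 OAc, C19 OTBDPS, C9 OPMB) | COc1ccc(cc1)COC[C@]2(CO)[C@@H](O)CC[C@@](C)(CO[Si](c3ccccc3)(c4ccccc4)C(C)(C)C)[C@H]2COC(C)=O | intermediate
19 | 2,2,6-trimethyl-4H-1,3-dioxin-4-one | CC1=CC(=O)OC(C)(C)O1 | starting material
20 | acetylketene | CC(=O)C=C=O | intermediate
21 | C20 acetoacetate (C1 hydroxyl free) | COc1ccc(cc1)COC[C@]2(COC(=O)CC(C)=O)[C@@H](O)CC[C@@](C)(CO[Si](c3ccccc3)(c4ccccc4)C(C)(C)C)[C@H]2COC(C)=O | intermediate
22 | C1 acetate of the C20 acetoacetate | COc1ccc(cc1)COC[C@]2(COC(=O)CC(C)=O)[C@@H](OC(C)=O)CC[C@@](C)(CO[Si](c3ccccc3)(c4ccccc4)C(C)(C)C)[C@H]2COC(C)=O | intermediate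
23 | C9 primary alcohol | OC[C@]2(COC(=O)CC(C)=O)[C@@H](OC(C)=O)CC[C@@](C)(CO[Si](c3ccccc3)(c4ccccc4)C(C)(C)C)[C@H]2COC(C)=O | intermediate
24 | C9 aldehyde | O=C[C@]2(COC(=O)CC(C)=O)[C@@H](OC(C)=O)CC[C@@](C)(CO[Si](c3ccccc3)(c4ccccc4)C(C)(C)C)[C@H]2COC(C)=O | intermediate
25 | spiro 3-acetyl-5,6-dihydro-2H-pyran-2-one | CC(=O)C3=C[C@]1(COC3=O)[C@@H](OC(C)=O)CC[C@@](C)(CO[Si](c2ccccc2)(c4ccccc4)C(C)(C)C)[C@H]1COC(C)=O | intermediate
26 | buta-1,3-diene | C=CC=C | starting material
27 | ring C adduct (cis-fused lactone/cyclohexene, acetyl on C8) | CC(=O)[C@]23CC=CC[C@H]2[C@]1(COC3=O)[C@@H](OC(C)=O)CC[C@@](C)(CO[Si](c4ccccc4)(c5ccccc5)C(C)(C)C)[C@H]1COC(C)=O | intermediate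
28 | C15 trimethylsilyl enol ether of 27 | C=C(O[Si](C)(C)C)[C@]23CC=CC[C@H]2[C@]1(COC3=O)[C@@H](OC(C)=O)CC[C@@](C)(CO[Si](c4ccccc4)(c5ccccc5)C(C)(C)C)[C@H]1COC(C)=O | intermediate
29 | bicyclo[3.2.1]octenone (C15 ketone, C11=C12) | C1C(=O)[C@]23C[C@H]1C=C[C@H]2[C@]1(COC3=O)[C@@H](OC(C)=O)CC[C@@](C)(CO[Si](c4ccccc4)(c5ccccc5)C(C)(C)C)[C@H]1COC(C)=O | intermediate
30 | saturated bicyclo[3.2.1]octan-15-one | C1C(=O)[C@]23C[C@H]1CC[C@H]2[C@]1(COC3=O)[C@@H](OC(C)=O)CC[C@@](C)(CO[Si](c4ccccc4)(c5ccccc5)C(C)(C)C)[C@H]1COC(C)=O | intermediate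
31 | C15 trimethylsilyl enol ether of 30 | C1=C(O[Si](C)(C)C)[C@]23C[C@H]1CC[C@H]2[C@]1(COC3=O)[C@@H](OC(C)=O)CC[C@@](C)(CO[Si](c4ccccc4)(c5ccccc5)C(C)(C)C)[C@H]1COC(C)=O | intermediate
32 | C16 dimethylaminomethyl ketone (C16 epimers) | CN(C)CC1C(=O)[C@]23C[C@H]1CC[C@H]2[C@]1(COC3=O)[C@@H](OC(C)=O)CC[C@@](C)(CO[Si](c4ccccc4)(c5ccccc5)C(C)(C)C)[C@H]1COC(C)=O | intermediate
33 | quaternary methiodide of 32 | C[N+](C)(C)CC1C(=O)[C@]23C[C@H]1CC[C@H]2[C@]1(COC3=O)[C@@H](OC(C)=O)CC[C@@](C)(CO[Si](c4ccccc4)(c5ccccc5)C(C)(C)C)[C@H]1COC(C)=O.[I-] | intermediate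
34 | O19-TBDPS ether of isodojaponin D | C=C1C(=O)[C@]23C[C@H]1CC[C@H]2[C@]1(COC3=O)[C@@H](OC(C)=O)CC[C@@](C)(CO[Si](c4ccccc4)(c5ccccc5)C(C)(C)C)[C@H]1COC(C)=O | intermediate
35 | isodojaponin D | C=C1C(=O)[C@]23C[C@H]1CC[C@H]2[C@]1(COC3=O)[C@@H](OC(C)=O)CC[C@@](C)(CO)[C@H]1COC(C)=O | target

Total step count: 26.
Longest linear sequence: 24 steps (5 to 35, steps 3 to 26); the dienophile arm adds steps 1 and 2.

Steps most likely to fail

Step 9. Three things may go wrong.
- The cycloaddition may stall, because both new bonds end at carbons that become quaternary or sit next to such a carbon.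
- The diene may be lost through a 1,5-hydrogen shift or polymerisation.
- The α-methyl group may erode the endo preference.

The fallback leaves the methyl group out of the cycloaddition and adds it afterwards, using known reaction types only. Diene 12 is combined under the same conditions, or in toluene at 110 °C, with the purchasable parent dienophile (5S)-5-[(1S,2R,5S)-menthyloxy]-2(5H)-furanone F1. Its thermal endo, anti-selective additions to 2-silyloxydienes are established, and the reaction should give the C4-unsubstituted cycloadduct F2. Deprotonation of F2 with LiN(iPr)2 (THF, −78 °C) and alkylation of the lactone enolate with MeI can only keep the cis ring fusion. The methyl group therefore enters on the convex face in place of H4, and the route is rejoined at 13.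

Step 20. The two flanks of the spiro lactone may be discriminated poorly. Addition at the neopentyl C9 may be sluggish, or the reaction may divert into hetero-Diels–Alder addition and diene polymerisation. The fallback delivers the diene intramolecularly from the C1 oxygen through a temporary silicon tether.
- From 21, buffered DDQ gives the C1,C9-diol F3.
- 2,2,6,6-Tetramethylpiperidine-1-oxyl (cat.) with PhI(OAc)2 oxidises only the primary alcohol, giving the C1-hydroxy C9-aldehyde F4.
- Piperidinium acetate closes the C1-hydroxy spiro lactone F5.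
- Chloro(buta-1,3-dien-2-yl)dimethylsilane and imidazole give the dienylsilyl ether F6.
- On warming in toluene, F6 should undergo a type 2 intramolecular Diels–Alder reaction. The four-atom tether C10–C1–O–Si lets C11 reach C9 and C14 reach C8 only on the C1 flank, giving the bridged vinylsiloxane F7.
- AgF in aqueous THF/MeOH protodesilylates the alkenylsiloxane with the alkene kept at C12=C13 and spares the TBDPS ether, giving the C1 alcohol F8.
- Acetylation (Ac2O, DMAP) rejoins the route at 27.

Step 8 (with the labile product of step 7). The β-hydroxy vinyl ketone may be consumed by oxa-Michael closure, retro-aldol cleavage or β-elimination before silicon ties it up. The fallback attaches silicon before the enone is unveiled.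
- From 10, tBu2SiHCl and imidazole silylate only the primary hydroxyl, giving the di-tert-butylhydridosilyl ether F9.
- Dess–Martin periodinane oxidises the allylic alcohol to the silyl-capped enone F10, which has no free hydroxyl.
- N-Bromosuccinimide turns Si–H into Si–Br, giving the bromosilyl ether F11.
- Et3N, with AgOTf to raise the electrophilicity of silicon, closes the enol silylene and rejoins the route at 12.

Further compounds
F1 | step 9 | (5S)-5-[(1S,2R,5S)-menthyloxy]-2(5H)-furanone | O=C1C=C[C@@H](O[C@H]2C[C@@H](C)CC[C@@H]2C(C)C)O1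
F2 | step 9 | C4-unsubstituted cycloadduct (H in place of C18) | COc1ccc(cc1)COC[C@]2(CO[Si](C(C)(C)C)(C(C)(C)C)O3)C3=CC[C@@H](C(=O)O4)[C@H]2[C@H]4O[C@H]5C[C@@H](C)CC[C@@H]5C(C)C
F3 | step 20 | C1,C9-diol of the C20 acetoacetate | OC[C@]2(COC(=O)CC(C)=O)[C@@H](O)CC[C@@](C)(CO[Si](c3ccccc3)(c4ccccc4)C(C)(C)C)[C@H]2COC(C)=O
F4 | step 20 | C1-hydroxy C9-aldehyde | O=C[C@]2(COC(=O)CC(C)=O)[C@@H](O)CC[C@@](C)(CO[Si](c3ccccc3)(c4ccccc4)C(C)(C)C)[C@H]2COC(C)=O
F5 | step 20 | C1-hydroxy spiro 3-acetyl-5,6-dihydro-2H-pyran-2-one | CC(=O)C3=C[C@]1(COC3=O)[C@@H](O)CC[C@@](C)(CO[Si](c2ccccc2)(c4ccccc4)C(C)(C)C)[C@H]1COC(C)=O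
F6 | step 20 | C1 (buta-1,3-dien-2-yl)dimethylsilyl ether of F5 | CC(=O)C3=C[C@]1(COC3=O)[C@@H](O[Si](C)(C)C(=C)C=C)CC[C@@](C)(CO[Si](c2ccccc2)(c4ccccc4)C(C)(C)C)[C@H]1COC(C)=O
F7 | step 20 | bridged vinylsiloxane (C12–Si–O–C1) | CC(=O)[C@]23CC=C4C[C@H]2[C@]1(COC3=O)[C@@H](O[Si]4(C)C)CC[C@@](C)(CO[Si](c5ccccc5)(c6ccccc6)C(C)(C)C)[C@H]1COC(C)=O
F8 | step 20 | C1 alcohol corresponding to 27 | CC(=O)[C@]23CC=CC[C@H]2[C@]1(COC3=O)[C@@H](O)CC[C@@](C)(CO[Si](c4ccccc4)(c5ccccc5)C(C)(C)C)[C@H]1COC(C)=O
F9 | step 8 | di-tert-butylhydridosilyl ether of the primary hydroxyl of 10 | C=CC(O)C(CO[SiH](C(C)(C)C)C(C)(C)C)COCc1ccc(OC)cc1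
F10 | step 8 | silyl-capped enone | C=CC(=O)C(CO[SiH](C(C)(C)C)C(C)(C)C)COCc1ccc(OC)cc1
F11 | step 8 | bromosilyl ether of the enone | C=CC(=O)C(CO[Si](Br)(C(C)(C)C)C(C)(C)C)COCc1ccc(OC)cc1
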